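**Plan**
Retrosynthesis: the 7-O-acetyl and the C6–H bond are removed first. Ring B is then cut at C6–C7 and C9–C10 together, giving β-cyclogeranoyl chloride (ring A with C5, C6, C10) and a chiral (Z)-γ-silyloxyallylstannane (C7–C9, C11–C17) that goes back to neryl acetate.
Forward: ring A is bought as β-cyclocitral and the side chain, with its 13Z alkene and 15-acetate, as neryl acetate. Ring B is closed last in one Lewis-acid operation, followed by C6 reduction, desilylation and 7-O-acetylation.
Enabling feature: C6 lies between the tetrasubstituted C5=C10 of ring A and the C7(O)–C8(Me)=C9 allyl unit. Ring B is therefore an acyl/β-carbon bis-electrophile (C6, C10) joined to an oxygenated allyl bis-nucleophile (C7, C9); the C8 methyl carries the cation and C8=C9 is its proton-loss product.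
Stereochemistry: C7 comes from a Li[AlH(OEt)(binaphtholate)] reduction relayed by two anti SE2′ steps, C10 from C7 through a chair transition state, C5 from axial protonation, C6 from hydride on the α face, and 13Z from neryl acetate.

Key step: step 9

Remark: atom numbers in the text are labdane numbers (ring A = C1–C5, C10; ring B = C5–C10).
Assumption: the (S)-binaphthol aluminium hydride is taken to give the (R)-carbinol 9 (stannyl group in the role of the unsaturated substituent); if the facial sense on this substrate is the opposite, the (R)-reagent is used.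

**Step 1**
Reactants: 1 β-cyclocitral
Product: 2 β-cyclogeranic acid
Conditions: NaClO2, NaH2PO4, 2-methylbut-2-ene, t-BuOH/H2O, 0 °C to rt
Reagents that add atoms: sodium chlorite NaClO2, [Na+].[O-]Cl=O
Why: The Pinnick oxidation should convert the hindered, non-enolisable enal into the acid while the hypochlorite by-product is trapped by 2-methylbut-2-ene, so the tetrasubstituted ring alkene is left alone.

**Step 2**
Reactants: 2 β-cyclogeranic acid
Product: 3 β-cyclogeranoyl chloride
Conditions: (COCl)2, DMF (cat.), CH2Cl2, 0 °C to rt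
Reagents that add atoms: oxalyl chloride, O=C(Cl)C(=O)Cl
Why: Chloride exchange through the Vilsmeier-type chloroiminium species should give the acid chloride under neutral, non-isomerising conditions.

**Step 3**
Reactants: 4 neryl acetate
Product: 5 (2Z,6E)-8-hydroxy-3,7-dimethylocta-2,6-dien-1-yl acetate
Conditions: SeO2 (cat.), t-BuOOH, salicylic acid (cat.), CH2Cl2, rt
Reagents that add atoms: tert-butyl hydroperoxide, CC(C)(C)OO
Why: SeO2-catalysed allylic hydroxylation (ene reaction followed by a 2,3-sigmatropic shift) should oxidise the (E)-methyl of the electron-rich isopropylidene end, the 2,3-alkene being deactivated by its allylic acetate.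

**Step 4**
Reactants: 5 (2Z,6E)-8-hydroxy-3,7-dimethylocta-2,6-dien-1-yl acetate
Product: 6 (2Z,6E)-3,7-dimethyl-8-oxoocta-2,6-dien-1-yl acetate
Conditions: MnO2, CH2Cl2, rt
Reagents that add atoms: none
Why: Allylic alcohol oxidation with MnO2 should give the enal without touching the ester or either alkene geometry.

**Step 5**
Reactants: 6 (2Z,6E)-3,7-dimethyl-8-oxoocta-2,6-dien-1-yl acetate
Product: 8 (2Z,6E)-3,7-dimethyl-8-oxo-8-(tributylstannyl)octa-2,6-dien-1-yl acetate, via lithium stannylcarbinolate 7 (not isolated)
Conditions: Bu3SnH (1.1 equiv), LiN(i-Pr)2 (1.05 equiv), THF, −78 °C; then 1,1′-(azodicarbonyl)dipiperidine, −78 to 0 °C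
Reagents that add atoms: tributyltin hydride Bu3SnH, CCCC[SnH](CCCC)CCCC
Why: 1,2-Addition of the stannyl anion to the aldehyde followed by hydride abstraction from the carbinolate by the azodicarboxamide should give the acylstannane, the acetate being spared at −78 °C because no excess amide base or stannyl anion is present.

**Step 6**
Reactants: 8 (2Z,6E)-3,7-dimethyl-8-oxo-8-(tributylstannyl)octa-2,6-dien-1-yl acetate
Product: 9 (2Z,6E,8R)-8-hydroxy-3,7-dimethyl-8-(tributylstannyl)octa-2,6-dien-1-yl acetate
Conditions: Li[AlH(OEt)((S)-1,1′-bi-2-naphtholate)] ((S)-BINAL-H), THF, −78 °C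
Reagents that add atoms: none
Why: Enantioface-selective hydride transfer (asymmetric carbonyl reduction with a binaphthol-modified aluminium hydride) should set C7 as R, the stannyl and alkenyl groups being differentiated in the six-membered transition state.

**Step 7**
Reactants: 9 (2Z,6E,8R)-8-hydroxy-3,7-dimethyl-8-(tributylstannyl)octa-2,6-dien-1-yl acetate
Product: 10 (2Z,6E,8R)-8-(tert-butyldimethylsilyloxy)-3,7-dimethyl-8-(tributylstannyl)octa-2,6-dien-1-yl acetate
Conditions: TBSCl, imidazole, DMF, 0 °C
Reagents that add atoms: tert-butyldimethylsilyl chloride, CC(C)(C)[Si](C)(C)Cl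
Why: Silyl ether formation under mild base should protect the labile α-hydroxystannane without touching the C–Sn bond, so the C7 configuration is retained.

**Step 8**
Reactants: 10 (2Z,6E,8R)-8-(tert-butyldimethylsilyloxy)-3,7-dimethyl-8-(tributylstannyl)octa-2,6-dien-1-yl acetate
Product: 11 (2Z,6R,7Z)-8-(tert-butyldimethylsilyloxy)-3,7-dimethyl-6-(tributylstannyl)octa-2,7-dien-1-yl acetate
Conditions: BF3·OEt2 (0.2 equiv), CH2Cl2, −78 °C
Reagents that add atoms: none
Why: Lewis acid-promoted intermolecular 1,3-stannyl migration (anti SE2′) should move tin to C9 and give the (Z)-enol silyl ether, the C7 configuration being transferred to C9 (R) because tin leaves and enters on opposite faces.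

**Step 9**
Reactants: 3 β-cyclogeranoyl chloride; 11 (2Z,6R,7Z)-8-(tert-butyldimethylsilyloxy)-3,7-dimethyl-6-(tributylstannyl)octa-2,7-dien-1-yl acetate
Product: 13 (5S,7S,10S,13Z)-7-(tert-butyldimethylsilyloxy)-6-oxolabda-8,13-dien-15-yl acetate, via acyclic dienone 12 (not isolated)
Conditions: 3 premixed with SnCl4 (2.2 equiv), CH2Cl2, −78 °C; then 11, 2,6-di-tert-butyl-4-methylpyridine, −78 to −30 °C; aq. NaHCO3
Reagents that add atoms: none
Why: Proposed new method: SnCl4 ionises the hindered acid chloride 3 to its linear acylium ion, which is attacked at C7 of 11 anti to the C9–Sn bond (SE2′) to give dienone 12 (C6–C7), and the same Lewis acid then activates the C5=C10–C6=O enone of 12 so that C9 of the C8=C9 alkene adds to the β-carbon C10 (C9–C10), the tertiary C8 cation losing H-9 to give the C8=C9 alkene and the tin enolate being protonated at C5 on work-up. The closest known reaction types are the tandem Friedel–Crafts acylation/Nazarov annulation of vinylsilanes with α,β-unsaturated acid chlorides, the Lewis acid-promoted SE2′ addition of γ-(silyloxy)allylstannanes to aldehydes and the Lewis acid-initiated enone–alkene cation cyclisation, and their combination on an acid chloride and an oxygenated allylstannane is what is new. Ring B closes in a 6-endo-trig mode at the alkene (conjugate, enol-endo at the enone) through a chair-like transition state. C7 (S) is fixed by the anti SE2′ transfer from the C9 stereocentre; C10 (S) follows from C7 because the 7-silyloxy group sits pseudo-axial (A(1,2) strain with the C8 methyl and dipole opposition to C6=O) while the C10 methyl is forced axial by ring A, which places the two trans; C5 (S) comes from axial protonation of the enolate on the α face, away from the axial C10 and C4 methyls. The step needs attack of the acylium at C7 and not C8 (secured by C–Sn hyperconjugation of the allylstannane), proton loss from C9 and not C7 (H-9 is axial and aligned with the empty orbital, H-7 is equatorial, and the hindered pyridine takes up the proton so that acid-mediated conjugation is avoided) and no participation of the C13=C14 alkene (deactivated by its allylic acetate).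

**Step 10**
Reactants: 13 (5S,7S,10S,13Z)-7-(tert-butyldimethylsilyloxy)-6-oxolabda-8,13-dien-15-yl acetate
Product: 14 (5S,6S,7S,10S,13Z)-7-(tert-butyldimethylsilyloxy)-6-hydroxylabda-8,13-dien-15-yl acetate
Conditions: NaBH4, CeCl3·7H2O, MeOH, −78 to −40 °C
Reagents that add atoms: none
Why: Luche reduction should deliver hydride to the C6 ketone from the α face, the β face being blocked by the axial C4 and C10 methyls, to give the axial 6β-alcohol (6S) with the acetate untouched.

**Step 11**
Reactants: 14 (5S,6S,7S,10S,13Z)-7-(tert-butyldimethylsilyloxy)-6-hydroxylabda-8,13-dien-15-yl acetate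
Product: 15 (5S,6S,7S,10S,13Z)-6,7-dihydroxylabda-8,13-dien-15-yl acetate
Conditions: HF·pyridine, THF, 0 °C to rt
Reagents that add atoms: none
Why: Fluoride-mediated desilylation should free the 7α-hydroxyl, and the trans-diaxial arrangement of O6 and O7 prevents acyl or silyl migration between them.

**Step 12**
Reactants: 15 (5S,6S,7S,10S,13Z)-6,7-dihydroxylabda-8,13-dien-15-yl acetate
Product: 16 (5S,6S,7S,10S,13Z)-6-hydroxylabda-8,13-diene-7,15-diyl diacetate (target)
Conditions: Ac2O, pyridine, CH2Cl2, 0 °C to rt
Reagents that add atoms: acetic anhydride, CC(=O)OC(C)=O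
Why: Site-selective acylation should acetylate the allylic 7α-hydroxyl while the 6β-hydroxyl, 1,3-diaxial to the C4 and C10 methyls, stays free under non-forcing conditions.

**Compound list**
1 | β-cyclocitral (2,6,6-trimethylcyclohex-1-ene-1-carbaldehyde) | CC1=C(C=O)C(C)(C)CCC1 | starting material
2 | β-cyclogeranic acid (2,6,6-trimethylcyclohex-1-ene-1-carboxylic acid) | CC1=C(C(=O)O)C(C)(C)CCC1 | intermediate
3 | β-cyclogeranoyl chloride | CC1=C(C(=O)Cl)C(C)(C)CCC1 | intermediate
4 | neryl acetate ((Z)-3,7-dimethylocta-2,6-dien-1-yl acetate) | CC(=O)OC/C=C(/C)CCC=C(C)C | starting material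
5 | (2Z,6E)-8-hydroxy-3,7-dimethylocta-2,6-dien-1-yl acetate | CC(=O)OC/C=C(/C)CC/C=C(\C)CO | intermediate
6 | (2Z,6E)-3,7-dimethyl-8-oxoocta-2,6-dien-1-yl acetate | CC(=O)OC/C=C(/C)CC/C=C(\C)C=O | intermediate
7 | lithium (2E,6Z)-8-acetoxy-2,6-dimethyl-1-(tributylstannyl)octa-2,6-dien-1-olate (racemic) | [Li+].CC(=O)OC/C=C(/C)CC/C=C(\C)C([O-])[Sn](CCCC)(CCCC)CCCC | intermediate
8 | (2Z,6E)-3,7-dimethyl-8-oxo-8-(tributylstannyl)octa-2,6-dien-1-yl acetate | CC(=O)OC/C=C(/C)CC/C=C(\C)C(=O)[Sn](CCCC)(CCCC)CCCC | intermediate
9 | (2Z,6E,8R)-8-hydroxy-3,7-dimethyl-8-(tributylstannyl)octa-2,6-dien-1-yl acetate | CC(=O)OC/C=C(/C)CC/C=C(\C)[C@H](O)[Sn](CCCC)(CCCC)CCCC | intermediate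
10 | (2Z,6E,8R)-8-(tert-butyldimethylsilyloxy)-3,7-dimethyl-8-(tributylstannyl)octa-2,6-dien-1-yl acetate | CC(=O)OC/C=C(/C)CC/C=C(\C)[C@H](O[Si](C)(C)C(C)(C)C)[Sn](CCCC)(CCCC)CCCC | intermediate
11 | (2Z,6R,7Z)-8-(tert-butyldimethylsilyloxy)-3,7-dimethyl-6-(tributylstannyl)octa-2,7-dien-1-yl acetate | CC(=O)OC/C=C(/C)CC[C@@H]([Sn](CCCC)(CCCC)CCCC)/C(C)=C\O[Si](C)(C)C(C)(C)C | intermediate
12 | (2Z,6E,8S)-8-(tert-butyldimethylsilyloxy)-3,7-dimethyl-9-oxo-9-(2,6,6-trimethylcyclohex-1-en-1-yl)nona-2,6-dien-1-yl acetate | CC1=C(C(=O)[C@@H](O[Si](C)(C)C(C)(C)C)/C(C)=C/CC/C(C)=C\COC(C)=O)C(C)(C)CCC1 | intermediate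
13 | (5S,7S,10S,13Z)-7-(tert-butyldimethylsilyloxy)-6-oxolabda-8,13-dien-15-yl acetate | CC(=O)OC/C=C(/C)CCC1=C(C)[C@H](O[Si](C)(C)C(C)(C)C)C(=O)[C@H]2C(C)(C)CCC[C@]12C | intermediate
14 | (5S,6S,7S,10S,13Z)-7-(tert-butyldimethylsilyloxy)-6-hydroxylabda-8,13-dien-15-yl acetate | CC(=O)OC/C=C(/C)CCC1=C(C)[C@H](O[Si](C)(C)C(C)(C)C)[C@@H](O)[C@H]2C(C)(C)CCC[C@]12C | intermediate
15 | (5S,6S,7S,10S,13Z)-6,7-dihydroxylabda-8,13-dien-15-yl acetate | CC(=O)OC/C=C(/C)CCC1=C(C)[C@H](O)[C@@H](O)[C@H]2C(C)(C)CCC[C@]12C | intermediate
16 | (5S,6S,7S,10S,13Z)-6-hydroxylabda-8,13-diene-7,15-diyl diacetate | CC(=O)OC/C=C(/C)CCC1=C(C)[C@H](OC(C)=O)[C@@H](O)[C@H]2C(C)(C)CCC[C@]12C | target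

**Totals**
Total step count: 12. Longest linear sequence: 10 steps (steps 3 to 12, from neryl acetate 4).

**Steps most likely to fail**

Step 9 (proposed new method). The allylstannane 11 may be transmetalated or protodestannylated by the Lewis acid before it is acylated, or the C8 cation may lose the C7 proton after ring closure, which would conjugate the ketone and erase the C7 stereocentre. The fallback uses known chemistry and separates the two bond formations. It sets out from 11 and 1: BF3·OEt2-promoted SE2′ addition of 11 to the aldehyde of β-cyclocitral 1 in CH2Cl2 at −78 °C should give the syn adduct (2Z,6E,8S,9S)-8-(tert-butyldimethylsilyloxy)-9-hydroxy-3,7-dimethyl-9-(2,6,6-trimethylcyclohex-1-en-1-yl)nona-2,6-dien-1-yl acetate F1. Dess–Martin oxidation of F1 gives dienone 12, now isolated. Compound 12 is then cyclised on its own with Me2AlCl in CH2Cl2 (an enone-initiated cation–olefin cyclisation in which the aluminium reagent also takes up the proton), and the route is rejoined at 13.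

Step 6. The enantioselectivity of hydride transfer may be eroded on this α-methyl-substituted acylstannane, and the labile hydroxystannane or the acetate may be partly lost. The fallback replaces asymmetric reduction by resolution. It sets out from 6: addition of Bu3SnLi and direct protonation, without the oxidation, gives the racemic carbinol (2Z,6E)-8-hydroxy-3,7-dimethyl-8-(tributylstannyl)octa-2,6-dien-1-yl acetate F2. Lipase-mediated acetylation of F2 with vinyl acetate (Burkholderia cepacia lipase, hexane, rt) is expected to acylate the (S)-enantiomer, which is removed as (2Z,6E,8S)-3,7-dimethyl-8-(tributylstannyl)octa-2,6-diene-1,8-diyl diacetate F3. The unreacted (R)-alcohol is 9, where the route is rejoined.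

Step 10. Facial selectivity of hydride addition may be poor, because the axial 7α-silyloxy group shields part of the α face, so some 6α-alcohol may form. The fallback switches from steric to hydroxyl-directed control. It sets out from 13: HF·pyridine first removes the silyl group to give the ketol (5S,7S,10S,13Z)-7-hydroxy-6-oxolabda-8,13-dien-15-yl acetate F4. Evans–Saksena reduction of F4 with Me4N[BH(OAc)3] in MeCN/AcOH at −20 °C should deliver hydride intramolecularly from the face of the 7α-hydroxyl and give the trans-diol 15, where the route is rejoined.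

**Further compounds**
F1 | step 9 | (2Z,6E,8S,9S)-8-(tert-butyldimethylsilyloxy)-9-hydroxy-3,7-dimethyl-9-(2,6,6-trimethylcyclohex-1-en-1-yl)nona-2,6-dien-1-yl acetate | CC1=C([C@H](O)[C@@H](O[Si](C)(C)C(C)(C)C)/C(C)=C/CC/C(C)=C\COC(C)=O)C(C)(C)CCC1
F2 | step 6 | (2Z,6E)-8-hydroxy-3,7-dimethyl-8-(tributylstannyl)octa-2,6-dien-1-yl acetate (racemic) | CC(=O)OC/C=C(/C)CC/C=C(\C)C(O)[Sn](CCCC)(CCCC)CCCC
F3 | step 6 | (2Z,6E,8S)-3,7-dimethyl-8-(tributylstannyl)octa-2,6-diene-1,8-diyl diacetate | CC(=O)OC/C=C(/C)CC/C=C(\C)[C@@H](OC(C)=O)[Sn](CCCC)(CCCC)CCCC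
F4 | step 10 | (5S,7S,10S,13Z)-7-hydroxy-6-oxolabda-8,13-dien-15-yl acetate | CC(=O)OC/C=C(/C)CCC1=C(C)[C@H](O)C(=O)[C@H]2C(C)(C)CCC[C@]12C
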